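**Retrosynthetic overview**
- The lactone ring is the only ring made in the route and is closed last, by acid lactonisation of a 3,3-diarylpropanoic acid released in one global hydrogenolysis (five benzyl groups and a stilbene C=C).
- Key disconnection C4–C4a: a stereoretentive sp3–sp2 Suzuki–Miyaura coupling of an enantioenriched β-boryl ester (a boron homoenolate, the caffeate β-carbon acting as nucleophile) with a ring A aryl iodide.
- The boron homoenolate comes from copper-catalysed asymmetric conjugate borylation of tribenzylated caffeic acid; this step sets C4.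
- The ring A iodide comes from 2,4-bis(benzyloxy)benzaldehyde by iodination and Horner–Wadsworth–Emmons olefination; the stilbene is the masked CH2CH2 linker.
- Ring order: the three benzene rings are bought; the lactone ring is formed in the final step.

Assumption: C4 of the target is read from the SMILES as (R), and the Josiphos antipode named in step 4 is taken to be the one that gives the (R)-boronate (checked by oxidising an aliquot to the β-hydroxy ester; the other antipode is equally available).

**Route**

Step 1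
Reactants: 1 2,4-bis(benzyloxy)benzaldehyde
Product: 2 2,4-bis(benzyloxy)-5-iodobenzaldehyde
Conditions: NIS (1.1 equiv), TFA (0.3 equiv), MeCN, rt, dark
Reagents that add atoms: N-iodosuccinimide, O=C1CCC(=O)N1I
Why: Electrophilic aromatic iodination goes to C5, which is para to one benzyloxy group, ortho to the other and meta to the formyl group, while C3 is blocked between the two benzyloxy groups.

Step 2
Reactants: 2 2,4-bis(benzyloxy)-5-iodobenzaldehyde; 3 diethyl (3,4-dimethoxybenzyl)phosphonate
Product: 4 1,5-bis(benzyloxy)-2-[(E)-2-(3,4-dimethoxyphenyl)ethenyl]-4-iodobenzene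
Conditions: KOtBu (1.3 equiv), THF, 0 °C to rt
Reagents that add atoms: none
Why: Horner–Wadsworth–Emmons olefination of the aldehyde with the benzylic phosphonate anion gives the (E)-stilbene and leaves the aryl iodide untouched; the alkene geometry is of no consequence because it is hydrogenated in step 6.

Step 3
Reactants: 5 caffeic acid, (E)-3-(3,4-dihydroxyphenyl)prop-2-enoic acid
Product: 6 benzyl (E)-3-[3,4-bis(benzyloxy)phenyl]prop-2-enoate
Conditions: BnBr (3.5 equiv), K2CO3 (4 equiv), DMF, 60 °C, N2
Reagents that add atoms: benzyl bromide, BrCc1ccccc1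
Why: Exhaustive Williamson O-alkylation of both phenols and the carboxylate gives the tribenzyl compound, so that every protecting group in the coupled product later falls in a single hydrogenolysis.

Step 4
Reactants: 6 benzyl (E)-3-[3,4-bis(benzyloxy)phenyl]prop-2-enoate
Product: 7 benzyl (3R)-3-[3,4-bis(benzyloxy)phenyl]-3-(4,4,5,5-tetramethyl-1,3,2-dioxaborolan-2-yl)propanoate
Conditions: CuCl (3 mol%), NaOtBu (6 mol%), (S)-1-[(Rp)-2-(diphenylphosphino)ferrocenyl]ethyldicyclohexylphosphine (Josiphos, 4 mol%), B2pin2 (1.1 equiv), MeOH (2 equiv), THF, rt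
Reagents that add atoms: bis(pinacolato)diboron, CC1(C)OB(OC1(C)C)B1OC(C)(C)C(C)(C)O1
Why: Copper-catalysed enantioselective conjugate borylation: the chiral Josiphos–copper boryl species adds boron to one face of the cinnamate β-carbon and MeOH protonates the copper enolate, which sets the (R) stereocentre and turns the normally electrophilic β-carbon into a configurationally stable nucleophilic homoenolate equivalent.

Step 5
Reactants: 7 benzyl (3R)-3-[3,4-bis(benzyloxy)phenyl]-3-(4,4,5,5-tetramethyl-1,3,2-dioxaborolan-2-yl)propanoate (1.5 equiv); 4 1,5-bis(benzyloxy)-2-[(E)-2-(3,4-dimethoxyphenyl)ethenyl]-4-iodobenzene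
Product: 8 benzyl (3R)-3-[3,4-bis(benzyloxy)phenyl]-3-{2,4-bis(benzyloxy)-5-[(E)-2-(3,4-dimethoxyphenyl)ethenyl]phenyl}propanoate
Conditions: Pd2(dba)3 (4 mol%), PPh3 (64 mol%, P:Pd 8:1), Ag2O (1.5 equiv), DME, 85 °C, 24 h
Reagents that add atoms: none
Why: Stereoretentive Suzuki–Miyaura coupling of a secondary benzylic pinacol boronate with an aryl iodide: Ag2O promotes a four-centre Pd–O–B transmetalation that transfers the benzylic carbon with retention and the excess PPh3 holds back β-hydride elimination, so the boron homoenolate carbon of (R)-7 is joined to the electrophilic iodide carbon of ring A to give (R)-8.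

Step 6
Reactants: 8 benzyl (3R)-3-[3,4-bis(benzyloxy)phenyl]-3-{2,4-bis(benzyloxy)-5-[(E)-2-(3,4-dimethoxyphenyl)ethenyl]phenyl}propanoate
Product: 10 (4R)-4-(3,4-dihydroxyphenyl)-6-[2-(3,4-dimethoxyphenyl)ethyl]-7-hydroxy-3,4-dihydro-2H-chromen-2-one, via hydroxy acid 9 (not isolated)
Conditions: H2 (1 atm), Pd/C (10 wt%), THF–EtOH, rt; filter under Ar; then TsOH·H2O (10 mol%), toluene–THF, 60 °C
Reagents that add atoms: none
Why: Heterogeneous hydrogenolysis cleaves the four aryl benzyl ethers and the benzyl ester and saturates the stilbene without touching the methyl ethers or the C–H stereocentre, and acid-catalysed lactonisation can only engage the phenol ortho to the stereocentre, so the six-membered lactone closes with C4 unchanged as (R).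

**Compound list**
1 | 2,4-bis(benzyloxy)benzaldehyde | O=Cc1ccc(OCc2ccccc2)cc1OCc1ccccc1 | starting material
2 | 2,4-bis(benzyloxy)-5-iodobenzaldehyde | O=Cc1cc(I)c(OCc2ccccc2)cc1OCc1ccccc1 | intermediate
3 | diethyl (3,4-dimethoxybenzyl)phosphonate | CCOP(=O)(Cc1ccc(OC)c(OC)c1)OCC | starting material
4 | 1,5-bis(benzyloxy)-2-[(E)-2-(3,4-dimethoxyphenyl)ethenyl]-4-iodobenzene | COc1ccc(/C=C/c2cc(I)c(OCc3ccccc3)cc2OCc2ccccc2)cc1OC | intermediate
5 | caffeic acid, (E)-3-(3,4-dihydroxyphenyl)prop-2-enoic acid | O=C(O)/C=C/c1ccc(O)c(O)c1 | starting material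
6 | benzyl (E)-3-[3,4-bis(benzyloxy)phenyl]prop-2-enoate | O=C(OCc1ccccc1)/C=C/c1ccc(OCc2ccccc2)c(OCc2ccccc2)c1 | intermediate
7 | benzyl (3R)-3-[3,4-bis(benzyloxy)phenyl]-3-(4,4,5,5-tetramethyl-1,3,2-dioxaborolan-2-yl)propanoate | O=C(OCc1ccccc1)C[C@@H](B1OC(C)(C)C(C)(C)O1)c1ccc(OCc2ccccc2)c(OCc2ccccc2)c1 | intermediate
8 | benzyl (3R)-3-[3,4-bis(benzyloxy)phenyl]-3-{2,4-bis(benzyloxy)-5-[(E)-2-(3,4-dimethoxyphenyl)ethenyl]phenyl}propanoate | O=C(OCc1ccccc1)C[C@@H](c1cc(/C=C/c2ccc(OC)c(OC)c2)c(OCc2ccccc2)cc1OCc1ccccc1)c1ccc(OCc2ccccc2)c(OCc2ccccc2)c1 | intermediate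
9 | (3R)-3-(3,4-dihydroxyphenyl)-3-{2,4-dihydroxy-5-[2-(3,4-dimethoxyphenyl)ethyl]phenyl}propanoic acid (hydroxy acid) | O=C(O)C[C@@H](c1cc(CCc2ccc(OC)c(OC)c2)c(O)cc1O)c1ccc(O)c(O)c1 | intermediate
10 | (4R)-4-(3,4-dihydroxyphenyl)-6-[2-(3,4-dimethoxyphenyl)ethyl]-7-hydroxy-3,4-dihydro-2H-chromen-2-one | COc1ccc(CCc2cc3c(cc2O)OC(=O)C[C@@H]3c2ccc(O)c(O)c2)cc1OC | target

**Totals**
Total step count: 6. Longest linear sequence: 4 steps (1 → 2 → 4 → 8 → 10, or 5 → 6 → 7 → 8 → 10).

**Steps most likely to fail, with fallbacks**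

1. Step 5, the key coupling. The combination of an ester-bearing benzylic boronate with an ortho-benzyloxy aryl iodide is untested. The risks are β-hydride elimination back to 6, slow transmetalation and partial loss of ee. The fallback changes the boron homoenolate and the transmetalation manifold. It sets out from 6: the borylation of step 4 is run with the antipodal Josiphos ligand to give benzyl (3S)-3-[3,4-bis(benzyloxy)phenyl]-3-(4,4,5,5-tetramethyl-1,3,2-dioxaborolan-2-yl)propanoate F1. This is converted with KHF2 in MeOH–H2O into potassium {(1S)-3-(benzyloxy)-1-[3,4-bis(benzyloxy)phenyl]-3-oxopropyl}trifluoroborate F2. F2 is coupled with 4 using Pd(OAc)2, 2-dicyclohexylphosphino-2′,4′,6′-triisopropylbiphenyl and K2CO3 in cyclopentyl methyl ether–H2O at 95 °C. In this manifold the carbonyl oxygen binds boron, β-hydride elimination is suppressed and transmetalation is invertive (open SE2), so the (S)-trifluoroborate comes back to the route at (R)-8.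

2. Step 6, the global hydrogenolysis. Pd/C may be poisoned by iodide, silver or phosphine residues from step 5, or may give partly debenzylated mixtures. The fallback separates the two tasks and sets out from 8. Homogeneous hydrogenation with [Ir(cod)(PCy3)(py)]PF6 (Crabtree's catalyst) and H2 in CH2Cl2 saturates only the stilbene and gives benzyl (3R)-3-[3,4-bis(benzyloxy)phenyl]-3-{2,4-bis(benzyloxy)-5-[2-(3,4-dimethoxyphenyl)ethyl]phenyl}propanoate F3. BCl3 with pentamethylbenzene as cation scavenger in CH2Cl2 at −78 °C then removes all five benzyl groups by Lewis-acid cleavage while the methyl ethers survive. This comes back to the route at 9, which is lactonised with TsOH as in step 6 to give 10.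

3. Step 4, the asymmetric borylation. The electron-rich cinnamate may give an ee below what a single-enantiomer synthesis needs. The fallback adds enrichment by crystallisation of a derivative instead of relying on catalyst control alone. It sets out from 6: the borylation is run as before and the crude boronate is treated with diethanolamine in Et2O to precipitate benzyl (3R)-3-[3,4-bis(benzyloxy)phenyl]-3-(1,3,6,2-dioxazaborocan-2-yl)propanoate (the N→B chelated diethanolamine boronate) F4. F4 is recrystallised to enantiopurity, then shaken with pinacol and dilute aqueous HCl in Et2O, which comes back to the route at 7.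

**Further compounds**
F1 | step 5 | benzyl (3S)-3-[3,4-bis(benzyloxy)phenyl]-3-(4,4,5,5-tetramethyl-1,3,2-dioxaborolan-2-yl)propanoate | O=C(OCc1ccccc1)C[C@H](B1OC(C)(C)C(C)(C)O1)c1ccc(OCc2ccccc2)c(OCc2ccccc2)c1
F2 | step 5 | potassium {(1S)-3-(benzyloxy)-1-[3,4-bis(benzyloxy)phenyl]-3-oxopropyl}trifluoroborate | O=C(OCc1ccccc1)C[C@H]([B-](F)(F)F)c1ccc(OCc2ccccc2)c(OCc2ccccc2)c1.[K+]
F3 | step 6 | benzyl (3R)-3-[3,4-bis(benzyloxy)phenyl]-3-{2,4-bis(benzyloxy)-5-[2-(3,4-dimethoxyphenyl)ethyl]phenyl}propanoate | O=C(OCc1ccccc1)C[C@@H](c1cc(CCc2ccc(OC)c(OC)c2)c(OCc2ccccc2)cc1OCc1ccccc1)c1ccc(OCc2ccccc2)c(OCc2ccccc2)c1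
F4 | step 4 | benzyl (3R)-3-[3,4-bis(benzyloxy)phenyl]-3-(1,3,6,2-dioxazaborocan-2-yl)propanoate (diethanolamine boronate) | O=C(OCc1ccccc1)C[C@@H]([B-]12OCC[NH+]1CCO2)c1ccc(OCc2ccccc2)c(OCc2ccccc2)c1
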